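**Retrosynthetic overview** (chromene atoms O1, C2–C8a; side chain C1'–C12' counted outward from C2, CO2H on C8')
1. Target ⇒ aryl silyl ether ⇒ the pyran ring, the only ring that is made (the benzene ring is bought), is closed last at O1–C8a by Pd etherification of a (Z)-2-bromostyrene, after a C4–C4a Heck union of an iodo-bromo-arene with the vinyl group of an acyclic (R)-hydroxy acid.
2. (Z)-Acrylic acid ⇒ C8'–C9' and C8'–CO2H from an α-metallated (Z)-enol carbamate: homoprenyl shifts from copper to C8' with inversion, then CO2.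
3. Key bond C5'–C6' ⇒ allylic bromide + lithiated allyl carbamate (a homoenolate reagent reacting through its γ-carbon).
4. Allylic bromide ⇒ SeO2 oxidation and bromination of (R)-linalool, which supplies C2 (R), its methyl, C3, C4 and C1'–C5' with the 3'E alkene.

Assumption: commercial (R)-(−)-linalool of ≥97% ee is used; its carbinol C–O bond is never broken, so its configuration becomes C2 of the target unchanged.

**Step 1**
Reactants: 1 (3R)-3,7-dimethylocta-1,6-dien-3-ol [(R)-(−)-linalool]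
Product: 2 (2E,6R)-2,6-dimethylocta-2,7-diene-1,6-diol
Conditions: SeO2 (0.4 equiv), t-BuOOH (2.5 equiv), salicylic acid (10 mol%), CH2Cl2, 0 °C to rt
Reagents that add atoms: tert-butyl hydroperoxide, CC(C)(C)OO
Why: Riley-type SeO2 allylic oxidation (ene reaction then 2,3-sigmatropic shift, SeO2 re-oxidised by t-BuOOH) hydroxylates only the (E)-methyl of the trisubstituted alkene and gives the (E)-allylic alcohol, while the (R)-carbinol centre of 1 is not touched.

**Step 2**
Reactants: 2 (2E,6R)-2,6-dimethylocta-2,7-diene-1,6-diol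
Product: 3 (3R,6E)-8-bromo-3,7-dimethylocta-1,6-dien-3-ol
Conditions: CBr4 (1.05 equiv), PPh3 (1.1 equiv), 2,6-lutidine, CH2Cl2, −30 to 0 °C
Reagents that add atoms: carbon tetrabromide, BrC(Br)(Br)Br
Why: the Appel reaction substitutes the unhindered primary allylic alcohol by SN2 at low temperature without allylic transposition, and the hindered tertiary alcohol, the stereocentre and the (E)-alkene stay as they are.

**Step 3**
Reactants: 4 prop-2-en-1-ol (allyl alcohol); 5 N,N-diisopropylcarbamoyl chloride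
Product: 6 prop-2-en-1-yl N,N-diisopropylcarbamate
Conditions: NaH, THF, 0 °C to reflux
Reagents that add atoms: none
Why: acyl substitution of the carbamoyl chloride by sodium allyloxide gives the Hoppe carbamate, whose diisopropylamide group later directs and stabilises lithiation.

**Step 4**
Reactants: 6 prop-2-en-1-yl N,N-diisopropylcarbamate; 3 (3R,6E)-8-bromo-3,7-dimethylocta-1,6-dien-3-ol
Product: 8 (1Z,5E,9R)-9-hydroxy-5,9-dimethylundeca-1,5,10-trien-1-yl N,N-diisopropylcarbamate, via 1-lithioallyl N,N-diisopropylcarbamate 7 (not isolated)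
Conditions: 6 (2.3 equiv), n-BuLi (2.2 equiv), TMEDA, Et2O, −78 °C; then 3, −78 to −40 °C; H2O
Reagents that add atoms: none
Why: Hoppe homoenolate alkylation, in which the chelated lithio-carbamate 7 (the β-carbon of a masked acrolein made nucleophilic) attacks the allylic bromide through its γ-carbon by SN2 at C5', so that two carbons that are both electrophilic in ordinary synthons are joined and the cisoid lithium chelate fixes the (Z)-enol carbamate, one extra equivalent of 7 being used up by the free OH of 3.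

**Step 5**
Reactants: 8 (1Z,5E,9R)-9-hydroxy-5,9-dimethylundeca-1,5,10-trien-1-yl N,N-diisopropylcarbamate; 9 5-bromo-2-methylpent-2-ene
Product: 15 (2Z,6E,10R)-10-hydroxy-6,10-dimethyl-2-(4-methylpent-3-en-1-yl)dodeca-2,6,11-trienoic acid, via homoprenylmagnesium bromide 10 (not isolated), via homoprenylcopper 11 (not isolated), via dilithiated enol carbamate 12 (not isolated), via lithium alkenyl(homoprenyl)cuprate 13 (not isolated), via rearranged alkenylcopper 14 (not isolated)
Conditions: 9, Mg, THF, then CuBr·SMe2, −40 °C; 8, s-BuLi (2.2 equiv), TMEDA, Et2O, −78 °C; combine, −78 to 0 °C; CO2 (1 atm), HMPA, P(OEt)3 (10 mol%), −20 °C to rt; aq. NH4Cl, citric acid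
Reagents that add atoms: carbon dioxide, O=C=O
Why: Proposed new method: deprotonation of the (Z)-enol carbamate gives α-oxy vinyl anion 12 (an acyl-anion equivalent at the future C8'), whose cuprate 13 undergoes 1,2-migration of homoprenyl from copper to carbon while the carbamate leaves, with inversion at the sp2 carbon, so that in 14 homoprenyl is trans and copper cis to the chain, and carboxylation of 14 with retention gives the (2Z)-acid; the closest known reactions are the Kocienski-type 1,2-metallate rearrangement of α-lithiated enol carbamates or dihydrofurans with cuprates followed by electrophile trapping and the Normant carboxylation of alkenylcopper reagents, here joined in one flask.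

**Step 6**
Reactants: 16 4-amino-3-methylphenol
Product: 17 2-methyl-4-(triisopropylsilyloxy)aniline
Conditions: i-Pr3SiCl, imidazole, DMF, rt
Reagents that add atoms: chlorotriisopropylsilane, CC(C)[Si](Cl)(C(C)C)C(C)C
Why: imidazole-promoted silylation is selective for the phenolic OH over the aniline nitrogen, and the bulky silyl ether survives every later step until fluoride.

**Step 7**
Reactants: 17 2-methyl-4-(triisopropylsilyloxy)aniline
Product: 18 2-iodo-6-methyl-4-(triisopropylsilyloxy)aniline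
Conditions: N-iodosuccinimide, MeCN, 0 °C to rt, dark
Reagents that add atoms: N-iodosuccinimide, O=C1CCC(=O)N1I
Why: electrophilic aromatic iodination goes ortho to the strongly activating NH2 group because its para position is blocked and the positions next to the bulky silyloxy group are hindered.

**Step 8**
Reactants: 18 2-iodo-6-methyl-4-(triisopropylsilyloxy)aniline
Product: 20 (4-bromo-3-iodo-5-methylphenoxy)triisopropylsilane, via arenediazonium bromide 19 (not isolated)
Conditions: t-BuONO (1.5 equiv), CuBr2 (1.2 equiv), MeCN, 0 to 60 °C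
Reagents that add atoms: copper dibromide CuBr2, [Cu+2].[Br-].[Br-]
Why: Sandmeyer-type bromodediazoniation replaces the amino group by bromine at the carbon that becomes C8a and leaves the more reactive C–I bond for the Heck reaction.

**Step 9**
Reactants: 15 (2Z,6E,10R)-10-hydroxy-6,10-dimethyl-2-(4-methylpent-3-en-1-yl)dodeca-2,6,11-trienoic acid; 20 (4-bromo-3-iodo-5-methylphenoxy)triisopropylsilane
Product: 21 (2Z,6E,10R,11E)-12-[2-bromo-3-methyl-5-(triisopropylsilyloxy)phenyl]-10-hydroxy-6,10-dimethyl-2-(4-methylpent-3-en-1-yl)dodeca-2,6,11-trienoic acid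
Conditions: Pd(OAc)2 (5 mol%), n-Bu4NCl, NaHCO3 (3.5 equiv), DMF, 60 °C
Reagents that add atoms: none
Why: Jeffery-type Mizoroki–Heck reaction in which zerovalent palladium inserts into C–I far faster than into the hindered C–Br, the aryl group adds to the terminal vinyl carbon and β-hydride elimination is only possible toward the benzylic position, giving the (E)-styrene without touching the carbinol centre or the trisubstituted alkenes.

**Step 10**
Reactants: 21 (2Z,6E,10R,11E)-12-[2-bromo-3-methyl-5-(triisopropylsilyloxy)phenyl]-10-hydroxy-6,10-dimethyl-2-(4-methylpent-3-en-1-yl)dodeca-2,6,11-trienoic acid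
Product: 23 (2Z,6E)-9-[(2R)-2,8-dimethyl-6-(triisopropylsilyloxy)-2H-chromen-2-yl]-6-methyl-2-(4-methylpent-3-en-1-yl)nona-2,6-dienoic acid, via 11Z-bromostyrene isomer 22 (not isolated)
Conditions: fac-Ir(ppy)3 (1 mol%), 450 nm LEDs, degassed 1,4-dioxane, rt; then Pd(OAc)2 (5 mol%), 2-(di-tert-butylphosphino)-1,1'-binaphthyl (7 mol%), Cs2CO3 (3.5 equiv), 80 °C, dark
Reagents that add atoms: none
Why: triplet energy transfer from photoexcited fac-Ir(ppy)3 isomerises the conjugated (E)-styrene to the twisted, poorly sensitised (Z)-isomer 22, whose tertiary alkoxide then closes the pyran ring by Buchwald-type palladium-catalysed intramolecular C–O coupling onto the aryl bromide, and because the C2–O bond is never broken the (R) configuration of linalool is retained.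

**Step 11**
Reactants: 23 (2Z,6E)-9-[(2R)-2,8-dimethyl-6-(triisopropylsilyloxy)-2H-chromen-2-yl]-6-methyl-2-(4-methylpent-3-en-1-yl)nona-2,6-dienoic acid
Product: 24 (2Z,6E)-9-[(2R)-6-hydroxy-2,8-dimethyl-2H-chromen-2-yl]-6-methyl-2-(4-methylpent-3-en-1-yl)nona-2,6-dienoic acid [(R)-sargachromenol]
Conditions: n-Bu4NF (2.5 equiv), THF, 0 °C, argon; aq. NH4Cl
Reagents that add atoms: none
Why: fluoride-induced cleavage of the aryl silyl ether, driven by the strength of the Si–F bond, frees the C6 phenol under conditions that leave the chromene, the alkenes and the (Z)-acid unchanged.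

**Compound list**
1 | (3R)-3,7-dimethylocta-1,6-dien-3-ol [(R)-(−)-linalool] | C=C[C@](C)(O)CCC=C(C)C | starting material
2 | (2E,6R)-2,6-dimethylocta-2,7-diene-1,6-diol | C=C[C@](C)(O)CC/C=C(\C)CO | intermediate
3 | (3R,6E)-8-bromo-3,7-dimethylocta-1,6-dien-3-ol | C=C[C@](C)(O)CC/C=C(\C)CBr | intermediate
4 | prop-2-en-1-ol | C=CCO | starting material
5 | N,N-diisopropylcarbamoyl chloride | CC(C)N(C(C)C)C(=O)Cl | starting material
6 | prop-2-en-1-yl N,N-diisopropylcarbamate | C=CCOC(=O)N(C(C)C)C(C)C | intermediate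
7 | 1-lithioprop-2-en-1-yl N,N-diisopropylcarbamate (TMEDA complex) | [Li]C(C=C)OC(=O)N(C(C)C)C(C)C | intermediate (not isolated)
8 | (1Z,5E,9R)-9-hydroxy-5,9-dimethylundeca-1,5,10-trien-1-yl N,N-diisopropylcarbamate | C=C[C@](C)(O)CC/C=C(\C)CC/C=C\OC(=O)N(C(C)C)C(C)C | intermediate
9 | 5-bromo-2-methylpent-2-ene | CC(C)=CCCBr | starting material
10 | (4-methylpent-3-en-1-yl)magnesium bromide | CC(C)=CCC[Mg]Br | intermediate (not isolated)
11 | (4-methylpent-3-en-1-yl)copper | CC(C)=CCC[Cu] | intermediate (not isolated)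
12 | lithium (3R,6E,10Z)-11-(diisopropylcarbamoyloxy)-11-lithio-3,7-dimethylundeca-1,6,10-trien-3-olate | C=C[C@](C)(O[Li])CC/C=C(\C)CC/C=C(/[Li])OC(=O)N(C(C)C)C(C)C | intermediate (not isolated)
13 | lithium cuprate from 12 and 11 (copper on the carbamate-bearing carbon, trans to the chain) | [Li+].C=C[C@](C)(O[Li])CC/C=C(\C)CC/C=C(/[Cu-]CCC=C(C)C)OC(=O)N(C(C)C)C(C)C | intermediate (not isolated)
14 | [(1Z,5E,9R)-9-(lithiooxy)-5,9-dimethyl-1-(4-methylpent-3-en-1-yl)undeca-1,5,10-trien-1-yl]copper | C=C[C@](C)(O[Li])CC/C=C(\C)CC/C=C(/CCC=C(C)C)[Cu] | intermediate (not isolated)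
15 | (2Z,6E,10R)-10-hydroxy-6,10-dimethyl-2-(4-methylpent-3-en-1-yl)dodeca-2,6,11-trienoic acid | C=C[C@](C)(O)CC/C=C(\C)CC/C=C(/CCC=C(C)C)C(=O)O | intermediate
16 | 4-amino-3-methylphenol | Cc1cc(O)ccc1N | starting material
17 | 2-methyl-4-(triisopropylsilyloxy)aniline | Cc1cc(O[Si](C(C)C)(C(C)C)C(C)C)ccc1N | intermediate
18 | 2-iodo-6-methyl-4-(triisopropylsilyloxy)aniline | Cc1cc(O[Si](C(C)C)(C(C)C)C(C)C)cc(I)c1N | intermediate
19 | 2-iodo-6-methyl-4-(triisopropylsilyloxy)benzenediazonium bromide | Cc1cc(O[Si](C(C)C)(C(C)C)C(C)C)cc(I)c1[N+]#N.[Br-] | intermediate (not isolated)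
20 | (4-bromo-3-iodo-5-methylphenoxy)triisopropylsilane | Cc1cc(O[Si](C(C)C)(C(C)C)C(C)C)cc(I)c1Br | intermediate
21 | (2Z,6E,10R,11E)-12-[2-bromo-3-methyl-5-(triisopropylsilyloxy)phenyl]-10-hydroxy-6,10-dimethyl-2-(4-methylpent-3-en-1-yl)dodeca-2,6,11-trienoic acid | Cc1cc(O[Si](C(C)C)(C(C)C)C(C)C)cc(/C=C/[C@](C)(O)CC/C=C(\C)CC/C=C(/CCC=C(C)C)C(=O)O)c1Br | intermediate
22 | (2Z,6E,10R,11Z)-12-[2-bromo-3-methyl-5-(triisopropylsilyloxy)phenyl]-10-hydroxy-6,10-dimethyl-2-(4-methylpent-3-en-1-yl)dodeca-2,6,11-trienoic acid | Cc1cc(O[Si](C(C)C)(C(C)C)C(C)C)cc(/C=C\[C@](C)(O)CC/C=C(\C)CC/C=C(/CCC=C(C)C)C(=O)O)c1Br | intermediate (not isolated)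
23 | (2Z,6E)-9-[(2R)-2,8-dimethyl-6-(triisopropylsilyloxy)-2H-chromen-2-yl]-6-methyl-2-(4-methylpent-3-en-1-yl)nona-2,6-dienoic acid | CC(C)=CCC/C(=C/CC/C(C)=C/CC[C@]1(C)C=Cc2cc(O[Si](C(C)C)(C(C)C)C(C)C)cc(C)c2O1)C(=O)O | intermediate
24 | (2Z,6E)-9-[(2R)-6-hydroxy-2,8-dimethyl-2H-chromen-2-yl]-6-methyl-2-(4-methylpent-3-en-1-yl)nona-2,6-dienoic acid [(R)-sargachromenol] | CC(C)=CCC/C(=C/CC/C(C)=C/CC[C@]1(C)C=Cc2cc(O)cc(C)c2O1)C(=O)O | target

**Totals**
Total step count: 11. Longest linear sequence: 7 steps (1 → 2 → 3 → 8 → 15 → 21 → 23 → 24; steps 1, 2, 4, 5, 9, 10, 11).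

**Three steps most likely to fail**

Step 4 (α- instead of γ-attack of 7, or SN2' at the allylic bromide). The fallback sets out from 3 and comes back at 15, building the acrylate by carbonyl olefination instead. Bromide 3 is alkylated with the lithium aza-enolate of commercial N-ethylidenecyclohexanamine (LDA, THF, −78 °C, 2.2 equiv) to give N-[(4E,8R)-8-hydroxy-4,8-dimethyldeca-4,9-dien-1-ylidene]cyclohexanamine F1. Mild hydrolysis (aq. tartaric acid, 0 °C) gives (4E,8R)-8-hydroxy-4,8-dimethyldeca-4,9-dienal F2. This is condensed under Still–Gennari conditions (KHMDS, 18-crown-6, THF, −78 °C) with methyl 2-[bis(2,2,2-trifluoroethoxy)phosphoryl]-6-methylhept-5-enoate F3, itself made from commercial methyl [bis(2,2,2-trifluoroethoxy)phosphoryl]acetate, NaH and 9. The product, methyl (2Z,6E,10R)-10-hydroxy-6,10-dimethyl-2-(4-methylpent-3-en-1-yl)dodeca-2,6,11-trienoate F4, is saponified (LiOH, THF/MeOH/H2O) to 15.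

Step 5 (the α-lithio carbamate may eliminate to an alkyne before the 1,2-shift, or the alkenylcopper may carboxylate poorly). The fallback sets out from 8 and comes back at 15, doing the 1,2-shift on boron and the carboxylation catalytically. Grignard reagent 10 and 2-isopropoxy-4,4,5,5-tetramethyl-1,3,2-dioxaborolane give 4,4,5,5-tetramethyl-2-(4-methylpent-3-en-1-yl)-1,3,2-dioxaborolane F5. This is added to dilithiated 12 at −78 °C and warmed, so that homoprenyl migrates from boron to carbon with loss of the carbamate and inversion, giving (3R,6E,10E)-3,7,15-trimethyl-11-(4,4,5,5-tetramethyl-1,3,2-dioxaborolan-2-yl)hexadeca-1,6,10,14-tetraen-3-ol F6. Copper-catalysed carboxylation of the alkenylboronate (CuCl(IPr), KOMe, CO2 1 atm, THF, 70 °C; IPr = 1,3-bis(2,6-diisopropylphenyl)imidazol-2-ylidene) with retention then gives 15.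

Step 10 (incomplete E→Z ratio; the doubly ortho-substituted aryl bromide and the free carboxylate may stall the palladium etherification). The fallback sets out from 21 and comes back at 23, making C8a the nucleophilic partner. Miyaura borylation of 21 (PdCl2(dppf), B2pin2, KOAc, 1,4-dioxane, 80 °C) gives (2Z,6E,10R,11E)-10-hydroxy-6,10-dimethyl-2-(4-methylpent-3-en-1-yl)-12-[3-methyl-2-(4,4,5,5-tetramethyl-1,3,2-dioxaborolan-2-yl)-5-(triisopropylsilyloxy)phenyl]dodeca-2,6,11-trienoic acid F7. The same fac-Ir(ppy)3/blue-light isomerisation gives its 11Z isomer, (2Z,6E,10R,11Z)-10-hydroxy-6,10-dimethyl-2-(4-methylpent-3-en-1-yl)-12-[3-methyl-2-(4,4,5,5-tetramethyl-1,3,2-dioxaborolan-2-yl)-5-(triisopropylsilyloxy)phenyl]dodeca-2,6,11-trienoic acid F8. Oxidative copper-promoted intramolecular etherification (Cu(OAc)2, pyridine, 4 Å sieves, O2, CH2Cl2, rt; Chan–Evans–Lam type) then gives 23.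

**Further compounds**
F1 | step 4 | N-[(4E,8R)-8-hydroxy-4,8-dimethyldeca-4,9-dien-1-ylidene]cyclohexanamine | C=C[C@](C)(O)CC/C=C(\C)CCC=NC1CCCCC1
F2 | step 4 | (4E,8R)-8-hydroxy-4,8-dimethyldeca-4,9-dienal | C=C[C@](C)(O)CC/C=C(\C)CCC=O
F3 | step 4 | methyl 2-[bis(2,2,2-trifluoroethoxy)phosphoryl]-6-methylhept-5-enoate | COC(=O)C(CCC=C(C)C)P(=O)(OCC(F)(F)F)OCC(F)(F)F
F4 | step 4 | methyl (2Z,6E,10R)-10-hydroxy-6,10-dimethyl-2-(4-methylpent-3-en-1-yl)dodeca-2,6,11-trienoate | C=C[C@](C)(O)CC/C=C(\C)CC/C=C(/CCC=C(C)C)C(=O)OC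
F5 | step 5 | 4,4,5,5-tetramethyl-2-(4-methylpent-3-en-1-yl)-1,3,2-dioxaborolane | CC(C)=CCCB1OC(C)(C)C(C)(C)O1
F6 | step 5 | (3R,6E,10E)-3,7,15-trimethyl-11-(4,4,5,5-tetramethyl-1,3,2-dioxaborolan-2-yl)hexadeca-1,6,10,14-tetraen-3-ol | C=C[C@](C)(O)CC/C=C(\C)CC/C=C(/CCC=C(C)C)B1OC(C)(C)C(C)(C)O1
F7 | step 10 | (2Z,6E,10R,11E)-10-hydroxy-6,10-dimethyl-2-(4-methylpent-3-en-1-yl)-12-[3-methyl-2-(4,4,5,5-tetramethyl-1,3,2-dioxaborolan-2-yl)-5-(triisopropylsilyloxy)phenyl]dodeca-2,6,11-trienoic acid | Cc1cc(O[Si](C(C)C)(C(C)C)C(C)C)cc(/C=C/[C@](C)(O)CC/C=C(\C)CC/C=C(/CCC=C(C)C)C(=O)O)c1B1OC(C)(C)C(C)(C)O1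
F8 | step 10 | (2Z,6E,10R,11Z)-10-hydroxy-6,10-dimethyl-2-(4-methylpent-3-en-1-yl)-12-[3-methyl-2-(4,4,5,5-tetramethyl-1,3,2-dioxaborolan-2-yl)-5-(triisopropylsilyloxy)phenyl]dodeca-2,6,11-trienoic acid | Cc1cc(O[Si](C(C)C)(C(C)C)C(C)C)cc(/C=C\[C@](C)(O)CC/C=C(\C)CC/C=C(/CCC=C(C)C)C(=O)O)c1B1OC(C)(C)C(C)(C)O1
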